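The target is disconnected at the O1–C8a aryl ether bond of the pyranone (C) ring. C8a sits next to C4a, the carbon that carries the C4 carbonyl, and C7 sits para to C4a, so a 2,4-difluoro-3-methoxybenzoyl A ring is used twice. In the key step the enolate oxygen of an α-formyl deoxybenzoin (a Z-hydroxymethylene ketone made from a Weinreb amide, a benzylic Grignard reagent and DMF dimethyl acetal) displaces the ortho fluoride and closes the six-membered ring in one operation. The fluoride that survives at C7, now para to the chromone carbonyl, is then exchanged for the prenyloxy group.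

Key step: step 5

Remark on the chemistry: the target has no stereocentre and no stereogenic double bond (the prenyl alkene ends in two methyl groups), so it is one achiral compound and no stereocontrol is needed. The only defined geometry in the route is the enol double bond of the key-step precursor.

**Step 1**
Reactants: 1 2,4-difluoro-3-methoxybenzoic acid
Product: 3 2,4-difluoro-N,3-dimethoxy-N-methylbenzamide, via acid chloride 2 (not isolated)
Conditions: (COCl)2, cat. DMF, CH2Cl2, 0 °C to rt; evaporate; then MeNH(OMe)·HCl, aq. K2CO3, CH2Cl2, 0 °C to rt
Reagents that add atoms: N,O-dimethylhydroxylamine hydrochloride, CNOC.Cl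
Why: Acid chloride formation followed by Schotten–Baumann N-acylation should give the Weinreb amide cleanly, because acylation of the hydroxylamine at 0 °C is far faster than any attack of this weak base on the fluorinated ring.

**Step 2**
Reactants: 3 2,4-difluoro-N,3-dimethoxy-N-methylbenzamide; 4 4-methoxybenzyl chloride
Product: 6 1-(2,4-difluoro-3-methoxyphenyl)-2-(4-methoxyphenyl)ethan-1-one, via 4-methoxybenzylmagnesium chloride 5 (not isolated)
Conditions: 4, Mg turnings (I2 activation), 2-MeTHF, 0–10 °C, slow addition; then 3, −10 to 0 °C; 1 M aq. HCl quench
Reagents that add atoms: none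
Why: Weinreb ketone synthesis, in which the magnesium-chelated tetrahedral adduct resists a second addition and releases the ketone only on acidic quench, while the low temperature keeps the Grignard reagent away from the ortho C–F bond.

**Step 3**
Reactants: 6 1-(2,4-difluoro-3-methoxyphenyl)-2-(4-methoxyphenyl)ethan-1-one; 7 N,N-dimethylformamide dimethyl acetal
Product: 8 (E)-1-(2,4-difluoro-3-methoxyphenyl)-3-(dimethylamino)-2-(4-methoxyphenyl)prop-2-en-1-one
Conditions: DMF-DMA (2–3 equiv), toluene, 90 °C
Reagents that add atoms: none
Why: Aminomethylenation of the doubly activated benzylic methylene of a deoxybenzoin with an amide acetal is a standard condensation, and the tertiary enaminone cannot cyclise or attack the ring (its geometry is lost in the next step and does not matter).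

**Step 4**
Reactants: 8 (E)-1-(2,4-difluoro-3-methoxyphenyl)-3-(dimethylamino)-2-(4-methoxyphenyl)prop-2-en-1-one
Product: 9 (Z)-1-(2,4-difluoro-3-methoxyphenyl)-3-hydroxy-2-(4-methoxyphenyl)prop-2-en-1-one
Conditions: 1 M aq. HCl, THF, rt
Reagents that add atoms: water, O
Why: Acid hydrolysis of a vinylogous amide (C-protonation, hydration of the iminium ion, loss of dimethylamine as its ammonium salt) should give the β-keto aldehyde as its hydrogen-bonded Z enol, and the acidic medium suppresses both amine attack on the ring and retro-Claisen deformylation.

**Step 5**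
Reactants: 9 (Z)-1-(2,4-difluoro-3-methoxyphenyl)-3-hydroxy-2-(4-methoxyphenyl)prop-2-en-1-one
Product: 10 7-fluoro-8-methoxy-3-(4-methoxyphenyl)-4H-chromen-4-one
Conditions: K2CO3 (2 equiv), dry DMF, 80 °C
Reagents that add atoms: none
Why: Carbonate deprotonates the acidic enol of 9, and the enolate oxygen adds to the fluorine-bearing ring carbon ortho to the ketone (the future C8a), giving a Meisenheimer anion whose charge is taken up by that ketone; loss of fluoride restores aromaticity and forms O1–C8a. The closest known reaction type is the base-mediated cyclisation of 2-fluoroaryl 1,3-dicarbonyl enolates to chromones and flavones, the oxygen counterpart of the 4-quinolone closure of 2-fluorobenzoyl enamines. The pyranone ring closes by a formally 6-endo-trig addition (the C8a=C4a π bond that accepts the electrons lies inside the new ring), followed by elimination. No stereocentre is formed; only the Z enolate, with its oxygen cis to the aroyl group, can reach the ring, and E/Z exchange through the delocalised enolate and the keto-aldehyde tautomer supplies it. The step needs ortho over para fluoride selectivity and O- over C-arylation: the tether lets the oxygen reach only the ortho carbon through a six-membered transition state, the para fluoride is poorly activated towards intermolecular attack while the ketone is part of the enolate, and C-attack would need a four-membered ring. Dry, hydroxide-free conditions should suppress retro-Claisen loss of the formyl group.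

**Step 6**
Reactants: 10 7-fluoro-8-methoxy-3-(4-methoxyphenyl)-4H-chromen-4-one; 11 prenol (3-methylbut-2-en-1-ol)
Product: 12 8-methoxy-3-(4-methoxyphenyl)-7-[(3-methylbut-2-en-1-yl)oxy]-4H-chromen-4-one
Conditions: prenol (3 equiv), Cs2CO3 (2 equiv), dry DMSO, 4 Å MS, 70 °C
Reagents that add atoms: none
Why: Intermolecular nucleophilic aromatic substitution (addition–elimination) at C7, whose Meisenheimer adduct is stabilised by the para C4 carbonyl, should prevail because fluoride loss is irreversible whereas alkoxide addition at C2 reverts to the chromone under dry conditions.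

**Compound list**
1 | 2,4-difluoro-3-methoxybenzoic acid | COc1c(F)ccc(C(=O)O)c1F | starting material
2 | 2,4-difluoro-3-methoxybenzoyl chloride | COc1c(F)ccc(C(=O)Cl)c1F | intermediate
3 | 2,4-difluoro-N,3-dimethoxy-N-methylbenzamide | CON(C)C(=O)c1ccc(F)c(OC)c1F | intermediate
4 | 4-methoxybenzyl chloride | COc1ccc(CCl)cc1 | starting material
5 | 4-methoxybenzylmagnesium chloride | COc1ccc(C[Mg]Cl)cc1 | intermediate
6 | 1-(2,4-difluoro-3-methoxyphenyl)-2-(4-methoxyphenyl)ethan-1-one | COc1ccc(CC(=O)c2ccc(F)c(OC)c2F)cc1 | intermediate
7 | N,N-dimethylformamide dimethyl acetal | COC(OC)N(C)C | starting material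
8 | (E)-1-(2,4-difluoro-3-methoxyphenyl)-3-(dimethylamino)-2-(4-methoxyphenyl)prop-2-en-1-one | CN(C)/C=C(\c1ccc(OC)cc1)C(=O)c1ccc(F)c(OC)c1F | intermediate
9 | (Z)-1-(2,4-difluoro-3-methoxyphenyl)-3-hydroxy-2-(4-methoxyphenyl)prop-2-en-1-one | COc1ccc(/C(=C/O)C(=O)c2ccc(F)c(OC)c2F)cc1 | intermediate
10 | 7-fluoro-8-methoxy-3-(4-methoxyphenyl)-4H-chromen-4-one | COc1ccc(-c2coc3c(OC)c(F)ccc3c2=O)cc1 | intermediate
11 | prenol (3-methylbut-2-en-1-ol) | CC(C)=CCO | starting material
12 | 8-methoxy-3-(4-methoxyphenyl)-7-[(3-methylbut-2-en-1-yl)oxy]-4H-chromen-4-one | COc1ccc(-c2coc3c(OC)c(OCC=C(C)C)ccc3c2=O)cc1 | target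

Total step count: 6
Longest linear sequence: 6 steps (1 → 3 → 6 → 8 → 9 → 10 → 12)

**Steps most likely to fail**

1. Step 6. Fluoride displacement at C7 may be slow, since the pyranone carbonyl is a weaker activator than a nitro or nitrile group and the 8-methoxy group crowds the site. Alkoxide addition at C2, opening of the pyranone and deformylation by traces of hydroxide could then take over. The fallback sets out from 10 and replaces the basic alkoxide by a weakly basic α-effect nucleophile, then forms the ether by O-alkylation. (E)-Benzaldoxime with K2CO3 in DMSO at about 80 °C should displace the fluoride to give (E)-benzaldehyde O-[8-methoxy-3-(4-methoxyphenyl)-4-oxo-4H-chromen-7-yl]oxime F1. This is not isolated: under the same basic conditions it should fragment to benzonitrile and the 7-phenoxide, which resists attack at C2. Acidification should give 7-hydroxy-8-methoxy-3-(4-methoxyphenyl)-4H-chromen-4-one F2. Williamson alkylation of F2 with prenyl bromide (K2CO3, acetone, reflux) comes back to the route at 12.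

2. Step 5. Ring closure of the stabilised enolate may be slow enough for retro-Claisen loss of the formyl group or intermolecular O-arylation to compete. The fallback closes the same ring through O1–C2 instead and sets out from 1.
   - Solid NaOH in 1,3-dimethyl-2-imidazolidinone at about 130 °C should replace the fluoride ortho to the carboxylate (carboxylate-directed substitution) and give 4-fluoro-2-hydroxy-3-methoxybenzoic acid F3.
   - EDC/HOBt coupling with N,O-dimethylhydroxylamine hydrochloride should give 4-fluoro-2-hydroxy-N,3-dimethoxy-N-methylbenzamide F4.
   - An excess of Grignard reagent 5 (one equivalent is spent on the phenol) should give 1-(4-fluoro-2-hydroxy-3-methoxyphenyl)-2-(4-methoxyphenyl)ethan-1-one F5.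
   - Heating F5 with acetal 7 in toluene should give (E)-3-(dimethylamino)-1-(4-fluoro-2-hydroxy-3-methoxyphenyl)-2-(4-methoxyphenyl)prop-2-en-1-one F6, not isolated. Its phenol adds to the aminomethylene carbon and expels dimethylamine (the classical isoflavone closure), which comes back to the route at 10.

3. Step 2. Wurtz homocoupling during formation of the benzylic Grignard reagent may lower its titre, and residual attack on the ortho C–F bond may erode the ketone. The fallback sets out from acid chloride 2 (made from 1 as in step 1) and chloride 4. Zinc insertion into 4 (Zn dust, LiCl, THF) should give 4-methoxybenzylzinc chloride F7 with little homocoupling. Palladium-catalysed acylation of F7 with 2 (Pd(PPh3)4, THF, rt; Negishi-type ketone synthesis, C–F bonds inert) comes back to the route at 6 without passing through 3.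

**Further compounds**
F1 | step 6 | (E)-benzaldehyde O-[8-methoxy-3-(4-methoxyphenyl)-4-oxo-4H-chromen-7-yl]oxime | COc1ccc(-c2coc3c(OC)c(O/N=C/c4ccccc4)ccc3c2=O)cc1
F2 | step 6 | 7-hydroxy-8-methoxy-3-(4-methoxyphenyl)-4H-chromen-4-one | COc1ccc(-c2coc3c(OC)c(O)ccc3c2=O)cc1
F3 | step 5 | 4-fluoro-2-hydroxy-3-methoxybenzoic acid | COc1c(F)ccc(C(=O)O)c1O
F4 | step 5 | 4-fluoro-2-hydroxy-N,3-dimethoxy-N-methylbenzamide | CON(C)C(=O)c1ccc(F)c(OC)c1O
F5 | step 5 | 1-(4-fluoro-2-hydroxy-3-methoxyphenyl)-2-(4-methoxyphenyl)ethan-1-one | COc1ccc(CC(=O)c2ccc(F)c(OC)c2O)cc1
F6 | step 5 | (E)-3-(dimethylamino)-1-(4-fluoro-2-hydroxy-3-methoxyphenyl)-2-(4-methoxyphenyl)prop-2-en-1-one | CN(C)/C=C(\c1ccc(OC)cc1)C(=O)c1ccc(F)c(OC)c1O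
F7 | step 2 | 4-methoxybenzylzinc chloride | COc1ccc(C[Zn]Cl)cc1
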